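**Remark on the chemistry (assumption):** (1S,5R)-bicyclo[3.1.0]hexan-2-one (1) is taken as a purchasable single enantiomer; it is the antipode of the more common (1R,5S) ketone and is made the same way from the enantiomeric epoxide. Atoms carry lindenane numbers (C1–C15, primes for the second half); compounds are numbered 1–27 in the order of the steps.

## Analysis of the target

The target is a C2-symmetric head-to-head dimer of a lindenane-type sesquiterpene lactone. Each half holds a cyclopropane (C1–C2–C3) fused to a cyclopentane (ring A: C1, C3, C4, C5, C10) with the exocyclic C4=C15 methylene, a cyclohexane (ring B: C5–C10) and an α-methyl butenolide (O–C8, C7=C11, C12=O, C13). The halves are joined by a cyclobutane built from C8, C9, C9' and C8', which makes nine rings in all.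

There are twelve stereocenters (C1, C3, C5, C8, C9, C10 and their primed partners). On ring A the cyclopropane methylene C2, the C14 methyl and C6 lie on one face, H5 and C9 on the other (trans A/B fusion). On ring B the C14 methyl, H9 and the lactone oxygen on C8 share one face and the cyclobutane bonds lie on the other. Across the cyclobutane C10 and C10' are trans and the two lactone oxygens are trans.

The sensitive groups are the two vinylcyclopropanes (acid, radicals, low-valent metals), the butenolides (base), and C5, which becomes epimerisable whenever C4 is a ketone because the trans-fused 5/6 ketone is the less stable fusion. The synthesis is hard because the four cyclobutane carbons are contiguous, fully substituted or tertiary, and flanked by the quaternary C10 centres, and every bond has to be made twice.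

The strategy rests on one feature. In each half C8 carries an oxygen and is bonded to C7, and the chain C7=C11–C12(=O)–O returns to that oxygen. This is the unit that an alkyne (C7≡C11), a ketone (C8=O) and one carbonyl carbon (C12) assemble. C8 and C8' are neighbours, so both ketones can belong to one cyclobutane-1,2-dione, and the tether C8–C9–C10–C5–C6–C7 closes ring B in the same event.

## Retrosynthetic reasoning

**C4=C15 and C4'=C15' (27 ⇒ 26 ⇒ 25).** The exocyclic alkenes are cut first, back to diketone 26 and its bis(dioxolane) 25. A methylene next to the cyclopropane, four atoms from an alkyne, would compete for a low-valent metal and would not survive the halogen oxidation that makes the dione, so C4 travels as a masked ketone. The ketal also removes the acidity of H5. Forward, the ketals must be hydrolysed and both ketones methylenated without enolising C4 toward C5.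

**C7–C8, C11–C12 and C12–O, twice (25 ⇒ 23).** These six cuts open both rings B and both butenolides and leave dione 23 with but-2-ynyl chains on C5 and C5'. The cut is made here because C8 is the only carbon of each half with a ring oxygen and C8/C8' are adjacent, so one four-membered 1,2-diketone supplies both. The gain is four rings, six skeletal bonds and the last two stereocenters in one operation on a C2-symmetric substrate. The forward reaction has to join each alkyne to the nearer ketone and one carbonyl unit, on the cyclobutane face that carries that half's C10, before the strained diketone is lost in other ways.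

**C8–C8' (23 ⇒ 22 ⇒ 21).** The dione comes from enediol bis(silyl ether) 22 and this from succinate diester 21 by reductive coupling of the ester carbonyls. Cutting C8–C8' turns the cyclobutane into an open succinate in which C9 and C9' are ordinary α-carbons that enolate chemistry can join and configure. Forward, a four-membered ring must close between two hindered esters and the enediol must be oxidised without touching alkynes or ketals.

**C5–C6 and C5'–C6' (21 ⇒ 20 ⇒ 19 ⇒ 16 + 17).** The butynyl chains are introduced with bromide 17 on the dimeric diketo diacid 16. At that stage C10 carries a methyl group on one face and a large branched C9 substituent on the other, so attack on the C5 enolate anti to the large group puts C6 syn to C14, as the target needs and as equilibration would also favour. In a monomer the two C10 substituents would be of similar size and the cyclopropane would bias C5 the wrong way. The C4 ketones must be free for this step and are masked again afterwards (21); as carboxylates the C8 groups cannot be acylated by the enolates.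

**C9–C9' (16 ⇒ 14 ⇒ 12).** The succinate is cut into two identical acyl units, joined forward by oxidative coupling of enolate 13. The two trans-diones that differ at both C9 and C9' are diastereomers and only the (9S,9'S) one leads to 27, so this bond needs control of absolute configuration; auxiliary 9 supplies it and is removed directly afterwards. C4 is a dioxolane in 12 so that only the imide is enolised.

**C9–C10 (12 ⇒ 11 ⇒ 8 ⇒ 7 ⇒ 5).** The acetic acid chain is traced to an allyl group, and this is disconnected from C10 as a conjugate addition to enone 5. The cyclopropane methylene covers one face of C10, so the new carbon enters anti to it and C14 ends syn, as in 27. The C4 carbonyl that drives the addition is the one needed later for the ketal, the C5 enolate and the methylene. A sigmatropic route from the C4 allylic alcohol was set aside: it delivers C9 to the face that carried the oxygen, which after carbonyl reduction of 5 from its open face is the wrong one, and it leaves C4 as an alkene carbon.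

**C10–C14 and the ring unsaturation (5 ⇒ 3 ⇒ 1).** Enone 5 is the β-methyl homologue of enone 3, the dehydrogenation product of ketone 1, which brings the cyclopropane and its two stereocenters. Mapping the carbonyl of 1 onto C4 keeps the oxygen where it is needed and avoids a 1,3-oxygen shift through a tertiary allylic cyclopropylcarbinyl cation, which is prone to skeletal rearrangement.

## Alternatives that were turned down

**Alternative 1:** C9–C10 and C9'–C10' are cut in succinic acid A1, formed by two Ireland–Claisen rearrangements of bis-allylic succinate A2 after double enolisation and O-silylation.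
- For: a chair transition state sets C9, C10, C9' and C10' together, and C9 follows from ketene-acetal geometry without an auxiliary. On this point it is stronger than the chosen route, which spends 9 and steps 5, 7 and 8 on C9/C9'.
- Against, for this target: the shift places C9 on the face that carried the ester oxygen. The target needs C9 anti to the cyclopropane methylene, so A2 requires the allylic alcohol epimer that direct reduction of 5 does not give, hence an inversion. Both ketene acetals must have the same geometry or C9 epimers result, and succinate enolates self-condense.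
- A1 closes no ring and has C4 as an alkene carbon, so ketone installation, the butynyl chains, the cyclobutane, rings B and the butenolides all remain. It replaces only steps 3–8 at about the same length. The chosen route keeps the C4 oxygen in place from 1 to 26 and closes four rings in one step.

**Alternative 2:** C3–C4 is cut in monomeric tricycle A3, closed from vinyl bromide A4 by zerovalent palladium (bulky trialkylphosphine, carbonate base, carboxylate shuttle) through cyclopropane C–H activation.
- For: ring A forms with the C4=C15 methylene already in place, so no late methylenation next to an epimerisable C5. Here it is stronger than steps 15 and 16.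
- Against: the cyclopropyl group of A4 has two diastereotopic methylene groups, and nothing in A4 favours the one that puts C2 syn to C14. The reductive elimination must also build the strained trans-fused ring system.
- A3 is a monomer at the ketone level of C8. Both C8 oxygens, both butenolides, the cyclobutane and the union of the halves remain, and the union would be a photochemical [2+2] dimerisation whose regiochemistry and facial course cannot be enforced. It gives one ring and one bond per half; the chosen step gives four rings and six bonds and fixes C8/C8' through C9/C9'.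

**Alternative 3:** C1–C3 is cut in tricycle A5, formed from eudesmane mesylate A6 by buffered solvolysis in a fluorinated alcohol: the C3=C4 alkene displaces the sulfonate, ring A contracts and the C4 cation loses a C15 proton.
- For: decalins like A6 come from annulation chemistry, and one step forms the cyclopropane, contracts the ring and frees the methylene, with inversion at C1 giving the cyclopropane syn to C14. For ring A alone it is the most economical.
- Against: the alkene lies in the same six-membered ring as the leaving group, so participation needs a boat-like ring A that the trans-decalin resists. The cyclopropylcarbinyl cation can also return to the homoallyl manifold, lose H5 or be captured, and the strained product can re-ionise.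
- Like A3, A5 is a monomer lacking all functionality at C8–C9 and still needs a dimerisation. The chosen route buys the cyclopropane in 1 and never places a cation next to it.

Key step: step 14

## Route

Step 1
Reactants: 1 (1S,5R)-bicyclo[3.1.0]hexan-2-one
Product: 3 (1S,5S)-bicyclo[3.1.0]hex-3-en-2-one, via lithium enolate 2 (not isolated)
Conditions: LiN(iPr)2, THF, −78 °C; then N-tert-butylbenzenesulfinimidoyl chloride, −78 °C
Reagents that add atoms: none
Why: Mukaiyama dehydrogenation: the enolate can form only toward C5 (C3 is a cyclopropane bridgehead), is sulfenylated at C5, and the sulfilimine eliminates syn across C5–C10 below room temperature, so no acid, radical or cation arises next to the cyclopropane; no stereocenter is created.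

Step 2
Reactants: 3 (1S,5S)-bicyclo[3.1.0]hex-3-en-2-one
Product: 5 (1S,5R)-4-methylbicyclo[3.1.0]hex-3-en-2-one, via bromomagnesium enolate 4 (not isolated)
Conditions: MeMgBr, CuBr·SMe2 (10 mol %), THF, −78 °C; then N-tert-butylbenzenesulfinimidoyl chloride, −78 °C → rt
Reagents that add atoms: methylmagnesium bromide, C[Mg]Br
Why: Copper-catalysed conjugate addition puts the methyl group (C14) on C10 and gives enolate 4 regiospecifically; the same sulfinimidoyl chloride dehydrogenates it in the flask (one-pot 1,4-addition–dehydrogenation), sulfur entering C5 trans to the new methyl and so cis to H10 as the syn-elimination needs. C10 returns to sp2, so the facial course of the methyl addition does not matter.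

Step 3
Reactants: 5 (1S,5R)-4-methylbicyclo[3.1.0]hex-3-en-2-one
Product: 7 (1S,4R,5R)-4-methyl-4-(prop-2-en-1-yl)bicyclo[3.1.0]hexan-2-one, via trimethylsilyl enol ether 6 (not isolated)
Conditions: allylMgBr, CuBr·SMe2, LiCl, TMSCl, THF, −78 °C; then 1 M HCl (work-up)
Reagents that add atoms: allylmagnesium bromide, C=CC[Mg]Br
Why: Conjugate allylation with an allylcopper reagent activated by TMSCl, a known way to make quaternary centres on β,β-disubstituted cyclopentenones; the nucleophile enters C10 anti to the cyclopropane methylene, so C14 ends syn to C2 and the future C9 anti, as in the target. Anionic copper chemistry is preferred to Lewis-acid-promoted addition because an O-activated bicyclo[3.1.0]hexenone can open to an aromatic ring.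

Step 4
Reactants: 7 (1S,4R,5R)-4-methyl-4-(prop-2-en-1-yl)bicyclo[3.1.0]hexan-2-one
Product: 8 2-[(1R,2S,5S)-2-methyl-4-oxobicyclo[3.1.0]hexan-2-yl]acetic acid
Conditions: RuCl3·xH2O (2 mol %), NaIO4, MeCN/EtOAc/H2O, 0 °C → rt
Reagents that add atoms: sodium periodate, [Na+].[O-]I(=O)(=O)=O; water, O
Why: RuO4-catalysed oxidative cleavage of the terminal alkene gives the acid one carbon shorter, turning the allyl group into the C9H2–C8O2H unit; the ketone and cyclopropane are inert and no stereocenter is touched.

Step 5
Reactants: 8 2-[(1R,2S,5S)-2-methyl-4-oxobicyclo[3.1.0]hexan-2-yl]acetic acid; 9 (S)-4-benzyloxazolidin-2-one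
Product: 11 (S)-4-benzyl-3-{2-[(1R,2S,5S)-2-methyl-4-oxobicyclo[3.1.0]hexan-2-yl]acetyl}oxazolidin-2-one, via mixed pivalic anhydride 10 (not isolated)
Conditions: PivCl, Et3N, THF, −20 °C; then 9, LiCl, rt
Reagents that add atoms: none
Why: Standard N-acylation of an Evans oxazolidinone through the mixed pivalic anhydride; the hindered pivaloyl carbonyl is not attacked, and the auxiliary is installed to control C9 in step 7.

Step 6
Reactants: 11 keto imide
Product: 12 C4 dioxolane (ethylene ketal) of 11
Conditions: TMSOCH2CH2OTMS, TMSOTf (cat.), CH2Cl2, −20 °C
Reagents that add atoms: 1,2-bis(trimethylsilyloxy)ethane, C[Si](C)(C)OCCO[Si](C)(C)C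
Why: Noyori ketalisation under anhydrous conditions, compatible with the imide; it removes the only other enolisable position (C5, α to C4) before the imide is enolised.

Step 7
Reactants: 12 dioxolane imide (two molecules)
Product: 14 (9S,9'S)-bis-imide (C9–C9' dimer of 12), via lithium Z-enolate 13 (not isolated)
Conditions: LiN(iPr)2, THF, −78 °C; then CuCl2, DMF, −78 → 0 °C
Reagents that add atoms: none
Why: Oxidative homocoupling of chiral N-acyl oxazolidinone enolates, a known route to C2-symmetric 2,3-disubstituted succinates; the chelated Z-enolate 13 is open only on the face remote from the benzyl group, so both new centres form with the same sense, which for this substitution pattern is (9S,9'S). The C9 radical has no β-hydrogen (C10 is quaternary), so disproportionation cannot compete with C–C coupling.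

Step 8
Reactants: 14 (9S,9'S)-bis-imide
Product: 16 (9S,9'S)-diketo succinic diacid (C9–C9' dimer of 8), via bis-dioxolane diacid 15 (not isolated)
Conditions: LiOH, H2O2, THF/H2O, 0 °C; Na2SO3; then 2 M HCl, THF, rt
Reagents that add atoms: hydrogen peroxide, OO; water, O
Why: Lithium hydroperoxide cleaves the exocyclic imide carbonyl selectively even in hindered cases and releases the recoverable auxiliary without touching C9; acidifying the same mixture hydrolyses both dioxolanes, freeing the C4 ketones for step 9.

Step 9
Reactants: 16 (9S,9'S)-diketo succinic diacid; 17 1-bromobut-2-yne (two equivalents)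
Product: 19 (9S,9'S)-diketo diacid with but-2-ynyl groups on C5 and C5' (C6 syn to C14), via tetralithium salt 18 (not isolated)
Conditions: LiN(iPr)2 (4.4 equiv), THF/DMPU, −78 °C; then 17, −78 → −30 °C; 1 M HCl (work-up)
Reagents that add atoms: none
Why: Kinetic enolate alkylation: only C5 and C5' can be enolised (C3 is a cyclopropane bridgehead, the C9–H bonds are α to carboxylates and flanked by fully substituted carbons), and as carboxylates the C8 groups cannot acylate the enolates. The bromide enters each C5 anti to the large branched C9 substituent on C10, that is syn to C14 and C2, which is the C5 configuration of the target and should also be the more stable one.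

Step 10
Reactants: 19 bis(butynyl) diketo diacid
Product: 20 dimethyl ester of 19
Conditions: TMSCHN2, toluene/MeOH, 0 °C → rt
Reagents that add atoms: (trimethylsilyl)diazomethane, C[Si](C)(C)C=[N+]=[N-]
Why: O-Methylation of the acids by diazomethane generated from TMSCHN2 and methanol; it is insensitive to the shielding at C8 and neutral, so C5 and C9 are not epimerised.

Step 11
Reactants: 20 bis(butynyl) diketo diester
Product: 21 bis(dioxolane) of 20 (ketals at C4 and C4')
Conditions: TMSOCH2CH2OTMS, TMSOTf (cat.), CH2Cl2, −20 → 0 °C
Reagents that add atoms: 1,2-bis(trimethylsilyloxy)ethane, C[Si](C)(C)OCCO[Si](C)(C)C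
Why: Noyori ketalisation works on hindered ketones at low temperature; it masks C4 against sodium in step 12 and against vinylcyclopropane chemistry in step 14, and any acid-induced equilibration at C5 should lead to the same, more stable epimer.

Step 12
Reactants: 21 bis(dioxolane) diester
Product: 22 trans-3,4-disubstituted 1,2-bis(trimethylsilyloxy)cyclobutene
Conditions: Na (dispersion), TMSCl, THF, ultrasound, 0 °C
Reagents that add atoms: chlorotrimethylsilane, C[Si](C)(C)Cl
Why: Rühlmann acyloin condensation: ester ketyl coupling forms C8–C8' and the four-membered ring while TMSCl traps methoxide and the enediolate, so neither Dieckmann condensation nor C9 epimerisation occurs and C9/C9' stay trans. Isolated dialkylalkynes and ketals are not reduced by sodium in an aprotic medium at this temperature.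

Step 13
Reactants: 22 bis(silyloxy)cyclobutene
Product: 23 trans-3,4-disubstituted cyclobutane-1,2-dione (bis-butynyl bis-dioxolane, 9S,9'S)
Conditions: Br2 (1.0 equiv), propylene oxide, CH2Cl2/pentane, −78 °C
Reagents that add atoms: none
Why: Bromine oxidation of a 1,2-bis(silyloxy)cyclobutene is the standard entry to cyclobutane-1,2-diones; the electron-rich enediol ether reacts at −78 °C far faster than the alkynes, and propylene oxide traps the TMSBr formed so that the dioxolanes survive. Moisture is excluded because the dione hydrates and ring-contracts.

Step 14
Reactants: 23 cyclobutane-1,2-dione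
Product: 25 bis(dioxolane) bis(butenolide) (27 with both C4=C15 groups replaced by dioxolanes), via keto mono-butenolide 24 (not isolated)
Conditions: Ru3(CO)12 (10 mol %), P(4-CF3C6H4)3 (30 mol %), CO (10 atm), toluene, 140 °C
Reagents that add atoms: carbon monoxide, [C-]#[O+]
Why: Proposed new method: Under CO, Ru3(CO)12 breaks down to mononuclear zerovalent ruthenium carbonyl species that bind the C7≡C11 alkyne together with the neighbouring C8 ketone, couple them oxidatively to an oxaruthenacyclopentene (C7–C8 bond), insert CO into the Ru–C11 bond and release the butenolide by C12–O reductive elimination; the sequence then repeats on keto mono-butenolide 24 at C8'. The closest known reactions are the Ru3(CO)12- or Mo(CO)6-mediated hetero-Pauson–Khand cyclocarbonylation of tethered alkynyl aldehydes and ketones and the Ru3(CO)12-catalysed three-component lactone synthesis that works best with 1,2-dicarbonyl compounds; what has not been shown is the double event on a cyclobutane-1,2-dione. Each ring B closes as a six-membered ring by C7–C8 formation inside the metallacycle, exo to both the alkyne and the carbonyl π-bond, and each butenolide closes as a five-membered ring in the C12–O reductive elimination. C8 and C8' are controlled by C9 and C9': the four-atom tether C9–C10–C5–C6 can deliver C7 only to the ketone face that carries its own C10 (cis 6/4 fusion), and because C10 and C10' are trans on the cyclobutane the two C7–C8 bonds form on opposite faces and the lactone oxygens end trans, as in 27. The step needs each alkyne to choose the nearer ketone (six- against seven-membered ring) and the cyclocarbonylation to outrun metal insertion into the C8–C8' bond; the short tether secures the first, and CO pressure with an electron-poor phosphine is meant to secure the second. The dioxolanes keep vinylcyclopropane and enyne pathways out, and after the first closure the remaining ketone is still activated by the α-acyloxy group on C8.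

Step 15
Reactants: 25 bis(dioxolane) bis(butenolide)
Product: 26 4,4'-diketone (15,15'-dinor-4,4'-dioxo analogue of 27)
Conditions: PPTS, THF/H2O (4:1), 50 °C
Reagents that add atoms: water, O
Why: Mild acid-catalysed ketal hydrolysis; the weak acid is chosen because the freed C4 ketone has an epimerisable trans ring-fusion centre at C5, which stronger acid or base would drive to the cis-fused isomer. The lactones and the cyclobutane are untouched.

Step 16
Reactants: 26 4,4'-diketone
Product: 27 target (CNP0265879.1)
Conditions: Zn, CH2Br2, TiCl4, THF/CH2Cl2, 0 °C → rt
Reagents that add atoms: dibromomethane, BrCBr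
Why: Takai–Lombardo methylenation: the zinc/titanium methylene reagent is non-basic and adds to hindered, enolisable ketones without epimerising C5, and unlike Cp2TiMe2 at the temperature it needs it leaves lactone carbonyls alone. Both C4=C15 bonds form, so the vinylcyclopropanes appear only after all metal and acid chemistry is over.

## Compound list

1 | (1S,5R)-bicyclo[3.1.0]hexan-2-one (carbonyl carbon becomes C4) | O=C1[C@H]2C[C@H]2CC1 | starting material
2 | lithium enolate of 1 (C4=C5) | [Li]OC1=CC[C@@H]2C[C@H]12 | intermediate (not isolated)
3 | (1S,5S)-bicyclo[3.1.0]hex-3-en-2-one | O=C1[C@H]2C[C@H]2C=C1 | intermediate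
4 | bromomagnesium enolate after methyl addition to C10 (methyl anti to the cyclopropane methylene) | Br[Mg]OC1=C[C@@H](C)[C@@H]2C[C@H]12 | intermediate (not isolated)
5 | (1S,5R)-4-methylbicyclo[3.1.0]hex-3-en-2-one | O=C1[C@H]2C[C@H]2C(C)=C1 | intermediate
6 | trimethylsilyl enol ether of 7 | C=CC[C@]1(C)C=C(O[Si](C)(C)C)[C@H]2C[C@@H]12 | intermediate (not isolated)
7 | (1S,4R,5R)-4-methyl-4-(prop-2-en-1-yl)bicyclo[3.1.0]hexan-2-one (allyl anti, methyl syn to the cyclopropane methylene) | C=CC[C@]1(C)CC(=O)[C@H]2C[C@@H]12 | intermediate
8 | 2-[(1R,2S,5S)-2-methyl-4-oxobicyclo[3.1.0]hexan-2-yl]acetic acid | OC(=O)C[C@]1(C)CC(=O)[C@H]2C[C@@H]12 | intermediate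
9 | (S)-4-benzyloxazolidin-2-one | O=C1N[C@@H](Cc2ccccc2)CO1 | starting material
10 | mixed anhydride of 8 and pivalic acid | CC(C)(C)C(=O)OC(=O)C[C@]1(C)CC(=O)[C@H]2C[C@@H]12 | intermediate (not isolated)
11 | (S)-4-benzyl-3-{2-[(1R,2S,5S)-2-methyl-4-oxobicyclo[3.1.0]hexan-2-yl]acetyl}oxazolidin-2-one | O=C(C[C@]1(C)CC(=O)[C@H]2C[C@@H]12)N1[C@@H](Cc2ccccc2)COC1=O | intermediate
12 | C4 dioxolane of 11 | O=C(C[C@]1(C)CC3(OCCO3)[C@H]2C[C@@H]12)N1[C@@H](Cc2ccccc2)COC1=O | intermediate
13 | lithium Z-enolate of 12 | [Li]O/C(=C\[C@]1(C)CC3(OCCO3)[C@H]2C[C@@H]12)N1[C@@H](Cc2ccccc2)COC1=O | intermediate (not isolated)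
14 | (9S,9'S)-bis-imide: succinyl bis[(S)-4-benzyloxazolidin-2-one] with a ring A unit (C4 dioxolane, configuration as in 8) on each of C9 and C9' | O=C1OC[C@H](Cc2ccccc2)N1C(=O)[C@H]([C@]1(C)CC3(OCCO3)[C@H]2C[C@@H]12)[C@H](C(=O)N1[C@@H](Cc2ccccc2)COC1=O)[C@]1(C)CC3(OCCO3)[C@H]2C[C@@H]12 | intermediate
15 | (9S,9'S)-bis(dioxolane) succinic diacid | OC(=O)[C@H]([C@]1(C)CC3(OCCO3)[C@H]2C[C@@H]12)[C@H](C(=O)O)[C@]1(C)CC3(OCCO3)[C@H]2C[C@@H]12 | intermediate (not isolated)
16 | (9S,9'S)-diketo succinic diacid (free C4 and C4' ketones) | OC(=O)[C@H]([C@]1(C)CC(=O)[C@H]2C[C@@H]12)[C@H](C(=O)O)[C@]1(C)CC(=O)[C@H]2C[C@@H]12 | intermediate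
17 | 1-bromobut-2-yne | CC#CCBr | starting material
18 | tetralithium salt of 16 (two carboxylates, two C4=C5 enolates) | [Li]OC(=O)[C@H]([C@]1(C)C=C(O[Li])[C@H]2C[C@@H]12)[C@H](C(=O)O[Li])[C@]1(C)C=C(O[Li])[C@H]2C[C@@H]12 | intermediate (not isolated)
19 | (9S,9'S)-diketo diacid with but-2-ynyl on C5 and C5' (C6 syn to C14 and C2) | OC(=O)[C@H]([C@]1(C)[C@@H](CC#CC)C(=O)[C@H]2C[C@@H]12)[C@H](C(=O)O)[C@]1(C)[C@@H](CC#CC)C(=O)[C@H]2C[C@@H]12 | intermediate
20 | dimethyl ester of 19 | COC(=O)[C@H]([C@]1(C)[C@@H](CC#CC)C(=O)[C@H]2C[C@@H]12)[C@H](C(=O)OC)[C@]1(C)[C@@H](CC#CC)C(=O)[C@H]2C[C@@H]12 | intermediate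
21 | bis(dioxolane) of 20 | COC(=O)[C@H]([C@]1(C)[C@@H](CC#CC)C3(OCCO3)[C@H]2C[C@@H]12)[C@H](C(=O)OC)[C@]1(C)[C@@H](CC#CC)C3(OCCO3)[C@H]2C[C@@H]12 | intermediate
22 | trans-3,4-disubstituted 1,2-bis(trimethylsilyloxy)cyclobutene (C8=C8') | C[Si](C)(C)OC4=C(O[Si](C)(C)C)[C@H]([C@]1(C)[C@@H](CC#CC)C3(OCCO3)[C@H]2C[C@@H]12)[C@H]4[C@]1(C)[C@@H](CC#CC)C3(OCCO3)[C@H]2C[C@@H]12 | intermediate
23 | (9S,9'S)-trans-3,4-disubstituted cyclobutane-1,2-dione, bis(butynyl) bis(dioxolane) (precursor of the key step) | CC#CC[C@H]1C3(OCCO3)[C@H]2C[C@H]2[C@]1(C)[C@H]1C(=O)C(=O)[C@@H]1[C@@]1(C)[C@@H]2C[C@@H]2C3(OCCO3)[C@@H]1CC#CC | intermediate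
24 | keto mono-butenolide (one ring B and one butenolide closed, C8' still a ketone) | C15(OCCO5)[C@H]2C[C@H]2[C@@]2(C)[C@H]1CC1=C(C)C(=O)O[C@]13[C@H]2[C@H](C3=O)[C@@]2(C)[C@@H]4C[C@@H]4C5(OCCO5)[C@@H]2CC#CC | intermediate (not isolated)
25 | bis(dioxolane) bis(butenolide): 27 with dioxolanes at C4 and C4' in place of the methylenes (product of the key step) | C15(OCCO5)[C@H]2C[C@H]2[C@@]2(C)[C@H]1CC1=C(C)C(=O)O[C@]13[C@H]2[C@H]1[C@@]2(C)[C@@H]4C[C@@H]4C5(OCCO5)[C@@H]2CC2=C(C)C(=O)O[C@@]213 | intermediate
26 | 4,4'-diketone (15,15'-dinor-4,4'-dioxo analogue of 27) | O=C1[C@H]2C[C@H]2[C@@]2(C)[C@H]1CC1=C(C)C(=O)O[C@]13[C@H]2[C@H]1[C@@]2(C)[C@@H]4C[C@@H]4C(=O)[C@@H]2CC2=C(C)C(=O)O[C@@]213 | intermediate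
27 | CNP0265879.1 | C=C1[C@H]2C[C@H]2[C@@]2(C)[C@H]1CC1=C(C)C(=O)O[C@]13[C@H]2[C@H]1[C@@]2(C)[C@@H]4C[C@@H]4C(=C)[C@@H]2CC2=C(C)C(=O)O[C@@]213 | target

## Step count and least certain steps

Total: 16 steps. Longest linear sequence: 16 steps (1 to 27); 9 and 17 enter as purchased reagents.

**Step 14 (key step).** The low-valent metal may insert into the strained C8–C8' bond of the dione with loss of CO, or reduce the dione to a metal enediolate, before the alkyne and ketone are coupled. The reaction may also stall after the first annulation, or C9 may epimerise by enolisation at 140 °C. Fallback (known chemistry, one annulation at a time on ordinary tethered alkynyl ketones): bis(silyl ether) 22 is methanolysed (dry MeOH, rt) to the acyloin F1 and silylated (TBSCl, imidazole, DMF) to silyl ether F2. Its single ketone is cyclocarbonylated (Mo(CO)6, DMSO, toluene, 100 °C) to mono-butenolide silyl ether F3, which TBAF/AcOH converts to alcohol F4. Dess–Martin periodinane then gives ketone 24, now isolated, and a second cyclocarbonylation under the same conditions gives 25. This sets out from 22, returns at 25, costs five steps instead of two, and also avoids the free dione 23 and step 13.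

**Step 3.** The allyl nucleophile may add 1,2 to the C4 carbonyl instead of 1,4, since allyl metals are the least reliable conjugate donors. Fallback from 5: vinylMgBr, CuBr·SMe2, TMSCl gives the vinyl silyl enol ether F5 (vinyl cuprates add reliably to β,β-disubstituted enones, again anti to the cyclopropane). 9-BBN followed by NaOH/H2O2 hydroborates the vinyl group and hydrolyses the enol ether to keto alcohol F6, and CrO3/H2SO4 in acetone oxidises it to acid 8, where the route resumes.

**Step 7.** The coupling joins two carbons that each carry a quaternary neighbour, so the enolate may be quenched or chlorinated faster than it dimerises, or double stereodifferentiation with the C10 centre may erode the selectivity at C9. Fallback, coupling made intramolecular on a C2-symmetric urea: two equivalents of mixed anhydride 10 acylate the dilithium salt of trans-4,5-diphenylimidazolidin-2-one (a single enantiomer, chosen for the 9S,9'S configuration) to diacyl urea F7, which is ketalised as in step 6 to F8. Double enolisation (LiN(iPr)2) and oxidation (CuCl2) close the seven-membered ring to F9, each phenyl group shielding its neighbouring enolate. LiOH/H2O2 then HCl, as in step 8, returns diacid 16.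

**Step 9.** Facial selectivity in the C–C bond formation at C5 may be poor, because the cyclopropane and C14 sit on the face the electrophile must use. Fallback, thermodynamic instead of kinetic control: the alkylation mixture is esterified as in step 10 and equilibrated with DBU in toluene at 60 °C. C5 is the only centre that can enolise there, and the isomer with C6 anti to the branched C9 substituent, which is 20, should predominate. The fallback sets out from and returns to 20 and makes no new compound.

**Step 16.** Methylenation of the hindered C4 ketones may be incomplete, or C5 may be lost through metal enolates. Fallback, Peterson olefination from 26: Me3SiCH2Li/CeCl3 (THF, −78 °C), too weakly basic to enolise C4, adds to both ketones to give bis(β-hydroxysilane) F10. KN(SiMe3)2 at 0 °C then eliminates silanolate to give 27; once C4 is a carbinol carbon, H5 is no longer acidic.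

## Further compounds

F1 | step 14 | acyloin from 22: trans-3,4-disubstituted 2-hydroxycyclobutanone (carbinol epimers) | OC4C(=O)[C@H]([C@]1(C)[C@@H](CC#CC)C3(OCCO3)[C@H]2C[C@@H]12)[C@H]4[C@]1(C)[C@@H](CC#CC)C3(OCCO3)[C@H]2C[C@@H]12
F2 | step 14 | tert-butyldimethylsilyl ether of F1 | CC(C)(C)[Si](C)(C)OC4C(=O)[C@H]([C@]1(C)[C@@H](CC#CC)C3(OCCO3)[C@H]2C[C@@H]12)[C@H]4[C@]1(C)[C@@H](CC#CC)C3(OCCO3)[C@H]2C[C@@H]12
F3 | step 14 | mono-butenolide with C8' as silyloxy carbinol | C15(OCCO5)[C@H]2C[C@H]2[C@@]2(C)[C@H]1CC1=C(C)C(=O)O[C@]13[C@H]2[C@H](C3O[Si](C)(C)C(C)(C)C)[C@@]2(C)[C@@H]4C[C@@H]4C5(OCCO5)[C@@H]2CC#CC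
F4 | step 14 | mono-butenolide with C8' as free carbinol | C15(OCCO5)[C@H]2C[C@H]2[C@@]2(C)[C@H]1CC1=C(C)C(=O)O[C@]13[C@H]2[C@H](C3O)[C@@]2(C)[C@@H]4C[C@@H]4C5(OCCO5)[C@@H]2CC#CC
F5 | step 3 | trimethylsilyl enol ether of the C10 vinyl adduct | C=C[C@]1(C)C=C(O[Si](C)(C)C)[C@H]2C[C@@H]12
F6 | step 3 | keto alcohol (C9H2–C8H2OH on C10) | OCC[C@]1(C)CC(=O)[C@H]2C[C@@H]12
F7 | step 7 | 1,3-diacyl-trans-4,5-diphenylimidazolidin-2-one, C4 ketones free (the urea auxiliary is drawn without stereodescriptors in F7–F9) | O=C1N(C(=O)C[C@]4(C)CC(=O)[C@H]5C[C@@H]45)C(c7ccccc7)C(c7ccccc7)N1C(=O)C[C@]4(C)CC(=O)[C@H]5C[C@@H]45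
F8 | step 7 | bis(dioxolane) of F7 | O=C1N(C(=O)C[C@]4(C)CC6(OCCO6)[C@H]5C[C@@H]45)C(c7ccccc7)C(c7ccccc7)N1C(=O)C[C@]4(C)CC6(OCCO6)[C@H]5C[C@@H]45
F9 | step 7 | (9S,9'S) intramolecular coupling product, succinyl bridge across the urea nitrogens | O=C1N2C(c7ccccc7)C(c7ccccc7)N1C(=O)[C@H]([C@]4(C)CC6(OCCO6)[C@H]5C[C@@H]45)[C@@H]([C@]4(C)CC6(OCCO6)[C@H]5C[C@@H]45)C2=O
F0 | step 9 | none | none
F10 | step 16 | bis(β-hydroxysilane): C4 and C4' as C(OH)CH2SiMe3 (carbinol epimers) | C[Si](C)(C)CC1(O)[C@H]2C[C@H]2[C@@]2(C)[C@H]1CC1=C(C)C(=O)O[C@]13[C@H]2[C@H]1[C@@]2(C)[C@@H]4C[C@@H]4C(O)(C[Si](C)(C)C)[C@@H]2CC2=C(C)C(=O)O[C@@]213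
A1 | alternative 1 | 2,3-bis(2-methylbicyclo[3.1.0]hex-3-en-2-yl)succinic acid | OC(=O)[C@H]([C@]1(C)C=C[C@H]2C[C@@H]12)[C@H](C(=O)O)[C@]1(C)C=C[C@H]2C[C@@H]12
A2 | alternative 1 | bis(4-methylbicyclo[3.1.0]hex-3-en-2-yl) succinate (ester oxygens anti to the cyclopropane methylene) | O=C(CCC(=O)O[C@H]1C=C(C)[C@@H]2C[C@H]12)O[C@H]1C=C(C)[C@@H]2C[C@H]12
A3 | alternative 2 | lindenane tricycle with C4=C15 methylene and C8 dioxolane | C=C1[C@H]2C[C@H]2[C@@]2(C)[C@H]1CCC3(OCCO3)C2
A4 | alternative 2 | ring B vinyl bromide with cyclopropyl and methyl on C10 and 1-bromovinyl on C5 | C=C(Br)[C@@H]1CCC3(OCCO3)C[C@@]1(C)C1CC1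
A5 | alternative 3 | lindenane tricycle with C4=C15 methylene and C7 dioxolane | C=C1[C@H]2C[C@H]2[C@@]2(C)[C@H]1CC3(OCCO3)CC2
A6 | alternative 3 | trans-eudesm-3-ene 1β-mesylate with C7 dioxolane | CS(=O)(=O)O[C@@H]1CC=C(C)[C@@H]2CC3(OCCO3)CC[C@@]12C
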